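**Retrosynthetic overview** (side chain numbered C1′ to C16′ from the benzylic carbon)
1. End game: fluoride release of the two aryl silyl ethers, O-acetylation at C5′, and a Wittig reaction of a C10′ aldehyde with an acyl ylide (from 4-methylpent-3-enoic acid) that brings in the (E)-enone and the prenyl ketone.
2. Key disconnection C4′–C5′: a proposed enantioselective nickel-catalysed reductive 1,4-coupling of an aryl 3-methylbuta-1,3-diene with a (2E)-3-methyl enal and Et3SiH. It forms the bond, the 5′S centre and the 2′E olefin in one step.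
3. Aryl diene: from 2-bromo-6-methylphenol (para-oxidation, reduction, bis-silylation) and hydrozirconated 2-methylbut-1-en-3-yne by Negishi coupling.
4. Enal: from geranyl acetate by cleavage of the distal olefin, acetal formation, deacetylation and MnO2 oxidation; the 6′E olefin is inherited from geraniol.
5. Rings: none is built; the single benzene ring is bought and only raised to the hydroquinone level.

Assumption: the facial sense induced by the chiral phosphine in the new step cannot be known beforehand; the neomenthyldiphenylphosphine enantiomer used is the one that proves to give the (S)-carbinol.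

**Route**

Step 1
Reactants: 1 2-bromo-6-methylphenol
Product: 3 2-bromo-6-methylbenzene-1,4-diol, via bromoquinone 2 (not isolated)
Conditions: (KSO3)2NO (2.5 equiv), KH2PO4, H2O/acetone, 0 °C to rt; then Na2S2O4 (aq), EtOAc, rt
Reagents that add atoms: potassium nitrosodisulfonate, [K+].[K+].[O-]S(=O)(=O)N([O])S(=O)(=O)[O-]
Why: Teuber oxidation of a 2,6-disubstituted phenol with a free para position gives only the para-quinone, which dithionite reduces in the same flask to the hydroquinone.

Step 2
Reactants: 3 2-bromo-6-methylbenzene-1,4-diol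
Product: 4 1-bromo-2,5-bis(tert-butyldimethylsilyloxy)-3-methylbenzene
Conditions: TBSCl (2.6 equiv), imidazole (5 equiv), DMF, 45 °C
Reagents that add atoms: tert-butyldimethylsilyl chloride, CC(C)(C)[Si](C)(C)Cl
Why: Imidazole-promoted O-silylation protects both phenols, the flanked one needing only mild warming.

Step 3
Reactants: 4 1-bromo-2,5-bis(tert-butyldimethylsilyloxy)-3-methylbenzene; 5 2-methylbut-1-en-3-yne
Product: 8 (E)-1-[2,5-bis(tert-butyldimethylsilyloxy)-3-methylphenyl]-3-methylbuta-1,3-diene, via dienylzirconocene chloride 6 (not isolated), via dienylzinc chloride 7 (not isolated)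
Conditions: 5 (1.5 equiv), Cp2Zr(H)Cl (1.4 equiv), THF, 0 °C to rt; then ZnCl2 (1.4 equiv), 4, Pd(OAc)2 (3 mol%), SPhos (6 mol%), THF, 50 °C
Reagents that add atoms: none
Why: Syn-hydrozirconation of the terminal alkyne (much faster than the 1,1-disubstituted alkene) gives the (E)-alkenyl metal, and zirconium-to-zinc transmetalation with Negishi cross-coupling keeps that geometry under base-free conditions that spare the aryl silyl ethers.

Step 4
Reactants: 9 geranyl acetate
Product: 11 (2E)-3-methyl-6-oxohex-2-enyl acetate, via epoxygeranyl acetate 10 (not isolated)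
Conditions: mCPBA (1.05 equiv), CH2Cl2, 0 °C; then H5IO6 (1.2 equiv), THF/H2O, 0 °C
Reagents that add atoms: meta-chloroperbenzoic acid, O=C(OO)c1cccc(Cl)c1
Why: Prilezhaev epoxidation picks the electron-rich distal olefin (the 2,3-olefin is deactivated by the allylic acetate), and periodic acid cleaves the epoxide to aldehyde plus acetone without touching the (E)-olefin.

Step 5
Reactants: 11 (2E)-3-methyl-6-oxohex-2-enyl acetate
Product: 13 (2E)-6,6-dimethoxy-3-methylhex-2-en-1-ol, via acetal acetate 12 (not isolated)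
Conditions: HC(OMe)3 (3 equiv), MeOH, PPTS (5 mol%), rt; then K2CO3 (0.3 equiv), rt
Reagents that add atoms: trimethyl orthoformate, COC(OC)OC; methanol, CO
Why: Acid-catalysed acetalisation driven by the orthoformate is followed in the same flask by base-catalysed transesterification of the acetate, to which the acetal is inert.

Step 6
Reactants: 13 (2E)-6,6-dimethoxy-3-methylhex-2-en-1-ol
Product: 14 (2E)-6,6-dimethoxy-3-methylhex-2-enal
Conditions: MnO2 (15 equiv), CH2Cl2, rt
Reagents that add atoms: none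
Why: MnO2 oxidation is selective for allylic alcohols and neutral, so the acetal and the (E)-geometry are kept.

Step 7
Reactants: 8 (E)-1-[2,5-bis(tert-butyldimethylsilyloxy)-3-methylphenyl]-3-methylbuta-1,3-diene; 14 (2E)-6,6-dimethoxy-3-methylhex-2-enal
Product: 15 2-[(2E,5S,6E)-10,10-dimethoxy-3,7-dimethyl-5-(triethylsilyloxy)deca-2,6-dienyl]-6-methyl-1,4-bis(tert-butyldimethylsilyloxy)benzene
Conditions: Ni(cod)2 (10 mol%), neomenthyldiphenylphosphine (20 mol%, the enantiomer that gives 15), 8 (1.5 equiv), Et3SiH (2 equiv, added over 4 h), THF, 0 °C to rt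
Reagents that add atoms: triethylsilane, CC[SiH](CC)CC
Why: Proposed new method: an enantioselective nickel-catalysed reductive 1,4-hydro(hydroxyalkyl)ation of a 1-aryl-3-methyl-1,3-diene with an enal, in which zerovalent nickel carrying the chiral monophosphine binds the diene and the C=O of 14 and undergoes oxidative cyclisation at the unsubstituted diene terminus C4′ on the Si face of the aldehyde (enantio-determining, sets 5′S), the resulting η3-allyl(alkoxy)nickel equilibrates by η3–η1–η3 so that the bulky C4′ chain sits syn (2′E olefin), and Si–H σ-bond metathesis followed by C–H reductive elimination at the less hindered benzylic terminus C1′ releases the linear silyl ether; the closest known reaction types are the nickel/triarylphosphine three-component reductive coupling of simple 1,3-dienes, aldehydes and Et3SiH to (E)-homoallyl silyl ethers and the chiral-monophosphine nickel reductive coupling of alkynes with aldehydes, neither shown in enantioselective form for an aryl diene that must deliver a trisubstituted (E)-olefin or for an enal partner.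

Step 8
Reactants: 15 2-[(2E,5S,6E)-10,10-dimethoxy-3,7-dimethyl-5-(triethylsilyloxy)deca-2,6-dienyl]-6-methyl-1,4-bis(tert-butyldimethylsilyloxy)benzene
Product: 16 (4E,6S,8E)-10-[2,5-bis(tert-butyldimethylsilyloxy)-3-methylphenyl]-6-hydroxy-4,8-dimethyldeca-4,8-dienal
Conditions: AcOH/THF/H2O (3:1:1), 30 °C
Reagents that add atoms: water, O
Why: Mild acid solvolysis removes the secondary triethylsilyl ether and hydrolyses the dimethyl acetal together, while the acid-stable aryl silyl ethers stay and the weak acid does not ionise the allylic carbinol, so 5′S is kept.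

Step 9
Reactants: 17 4-methylpent-3-enoic acid; 18 ethyltriphenylphosphonium bromide
Product: 21 6-methyl-2-(triphenylphosphoranylidene)hept-5-en-3-one, via acid chloride 19 (not isolated), via ethylidene ylide 20 (not isolated)
Conditions: 17, (COCl)2 (1.2 equiv), DMF (cat.), CH2Cl2, 0 °C to rt, evaporate; 18 (2.1 equiv), NaN(SiMe3)2 (2.05 equiv), THF, 0 °C; add 19, −78 °C to rt
Reagents that add atoms: none
Why: C-acylation of the non-stabilised ylide by the acid chloride and transylidation by the second equivalent give the stabilised acyl ylide, and at −78 °C acylation outruns ketene formation and olefin migration.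

Step 10
Reactants: 16 (4E,6S,8E)-10-[2,5-bis(tert-butyldimethylsilyloxy)-3-methylphenyl]-6-hydroxy-4,8-dimethyldeca-4,8-dienal; 21 6-methyl-2-(triphenylphosphoranylidene)hept-5-en-3-one
Product: 22 2-[(2E,5S,6E,10E)-5-hydroxy-3,7,11,15-tetramethyl-12-oxohexadeca-2,6,10,14-tetraenyl]-6-methyl-1,4-bis(tert-butyldimethylsilyloxy)benzene
Conditions: 21 (1.6 equiv), toluene, 90 °C, argon
Reagents that add atoms: none
Why: Wittig olefination with a stabilised α-methyl acyl ylide gives the (E)-trisubstituted enone under neutral conditions that tolerate the free alcohol and do not enolise the β,γ-unsaturated ketone.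

Step 11
Reactants: 22 2-[(2E,5S,6E,10E)-5-hydroxy-3,7,11,15-tetramethyl-12-oxohexadeca-2,6,10,14-tetraenyl]-6-methyl-1,4-bis(tert-butyldimethylsilyloxy)benzene
Product: 23 (2E,5S,6E,10E)-1-[2,5-bis(tert-butyldimethylsilyloxy)-3-methylphenyl]-3,7,11,15-tetramethyl-12-oxohexadeca-2,6,10,14-tetraen-5-yl acetate
Conditions: Ac2O (3 equiv), pyridine (6 equiv), DMAP (5 mol%), CH2Cl2, 0 °C
Reagents that add atoms: acetic anhydride, CC(=O)OC(C)=O
Why: DMAP-catalysed O-acylation does not break the C5′–O bond, so the (S)-configuration is retained, and the weak amine bases at 0 °C do not move the skipped olefin into conjugation.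

Step 12
Reactants: 23 (2E,5S,6E,10E)-1-[2,5-bis(tert-butyldimethylsilyloxy)-3-methylphenyl]-3,7,11,15-tetramethyl-12-oxohexadeca-2,6,10,14-tetraen-5-yl acetate
Product: 24 (2E,5S,6E,10E)-1-(2,5-dihydroxy-3-methylphenyl)-3,7,11,15-tetramethyl-12-oxohexadeca-2,6,10,14-tetraen-5-yl acetate
Conditions: TBAF (2.4 equiv), AcOH (2.6 equiv), THF, 0 °C, argon; degassed pH 6 buffer work-up
Reagents that add atoms: none
Why: Fluoride-induced desilylation is fast for aryl silyl ethers, and the acetic acid buffer protects the acetate and the β,γ-unsaturated ketone from base while argon keeps the hydroquinone from oxidising.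

**Compound list**
1 | 2-bromo-6-methylphenol | Cc1cccc(Br)c1O | starting material
2 | 2-bromo-6-methyl-1,4-benzoquinone | CC1=CC(=O)C=C(Br)C1=O | intermediate
3 | 2-bromo-6-methylbenzene-1,4-diol | Cc1cc(O)cc(Br)c1O | intermediate
4 | 1-bromo-2,5-bis(tert-butyldimethylsilyloxy)-3-methylbenzene | Cc1cc(O[Si](C)(C)C(C)(C)C)cc(Br)c1O[Si](C)(C)C(C)(C)C | intermediate
5 | 2-methylbut-1-en-3-yne | C=C(C)C#C | starting material
6 | chlorobis(cyclopentadienyl)[(1E)-3-methylbuta-1,3-dienyl]zirconium | C=C(C)/C=C/[Zr](Cl)(C1C=CC=C1)C1C=CC=C1 | intermediate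
7 | chloro[(1E)-3-methylbuta-1,3-dienyl]zinc | C=C(C)/C=C/[Zn]Cl | intermediate
8 | (E)-1-[2,5-bis(tert-butyldimethylsilyloxy)-3-methylphenyl]-3-methylbuta-1,3-diene | C=C(C)/C=C/c1cc(O[Si](C)(C)C(C)(C)C)cc(C)c1O[Si](C)(C)C(C)(C)C | intermediate
9 | geranyl acetate, (2E)-3,7-dimethylocta-2,6-dienyl acetate | CC(=O)OC/C=C(\C)CCC=C(C)C | starting material
10 | (2E)-6,7-epoxy-3,7-dimethyloct-2-enyl acetate (racemic epoxide) | CC(=O)OC/C=C(\C)CCC1OC1(C)C | intermediate
11 | (2E)-3-methyl-6-oxohex-2-enyl acetate | CC(=O)OC/C=C(\C)CCC=O | intermediate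
12 | (2E)-6,6-dimethoxy-3-methylhex-2-enyl acetate | CC(=O)OC/C=C(\C)CCC(OC)OC | intermediate
13 | (2E)-6,6-dimethoxy-3-methylhex-2-en-1-ol | OC/C=C(\C)CCC(OC)OC | intermediate
14 | (2E)-6,6-dimethoxy-3-methylhex-2-enal | O=C/C=C(\C)CCC(OC)OC | intermediate
15 | 2-[(2E,5S,6E)-10,10-dimethoxy-3,7-dimethyl-5-(triethylsilyloxy)deca-2,6-dienyl]-6-methyl-1,4-bis(tert-butyldimethylsilyloxy)benzene | CC[Si](CC)(CC)O[C@H](/C=C(\C)CCC(OC)OC)C/C(C)=C/Cc1cc(O[Si](C)(C)C(C)(C)C)cc(C)c1O[Si](C)(C)C(C)(C)C | intermediate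
16 | (4E,6S,8E)-10-[2,5-bis(tert-butyldimethylsilyloxy)-3-methylphenyl]-6-hydroxy-4,8-dimethyldeca-4,8-dienal | O[C@H](/C=C(\C)CCC=O)C/C(C)=C/Cc1cc(O[Si](C)(C)C(C)(C)C)cc(C)c1O[Si](C)(C)C(C)(C)C | intermediate
17 | 4-methylpent-3-enoic acid | CC(C)=CCC(=O)O | starting material
18 | ethyltriphenylphosphonium bromide | CC[P+](c1ccccc1)(c1ccccc1)c1ccccc1.[Br-] | starting material
19 | 4-methylpent-3-enoyl chloride | CC(C)=CCC(=O)Cl | intermediate
20 | ethylidenetriphenylphosphorane | CC=P(c1ccccc1)(c1ccccc1)c1ccccc1 | intermediate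
21 | 6-methyl-2-(triphenylphosphoranylidene)hept-5-en-3-one | CC(C)=CCC(=O)C(C)=P(c1ccccc1)(c1ccccc1)c1ccccc1 | intermediate
22 | 2-[(2E,5S,6E,10E)-5-hydroxy-3,7,11,15-tetramethyl-12-oxohexadeca-2,6,10,14-tetraenyl]-6-methyl-1,4-bis(tert-butyldimethylsilyloxy)benzene | O[C@H](/C=C(\C)CC/C=C(\C)C(=O)CC=C(C)C)C/C(C)=C/Cc1cc(O[Si](C)(C)C(C)(C)C)cc(C)c1O[Si](C)(C)C(C)(C)C | intermediate
23 | (2E,5S,6E,10E)-1-[2,5-bis(tert-butyldimethylsilyloxy)-3-methylphenyl]-3,7,11,15-tetramethyl-12-oxohexadeca-2,6,10,14-tetraen-5-yl acetate | CC(=O)O[C@H](/C=C(\C)CC/C=C(\C)C(=O)CC=C(C)C)C/C(C)=C/Cc1cc(O[Si](C)(C)C(C)(C)C)cc(C)c1O[Si](C)(C)C(C)(C)C | intermediate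
24 | (2E,5S,6E,10E)-1-(2,5-dihydroxy-3-methylphenyl)-3,7,11,15-tetramethyl-12-oxohexadeca-2,6,10,14-tetraen-5-yl acetate (CNP0186948.1) | CC(=O)O[C@H](/C=C(\C)CC/C=C(\C)C(=O)CC=C(C)C)C/C(C)=C/Cc1cc(O)cc(C)c1O | target

**Totals**
Total step count: 12. Longest linear sequence: 8 steps (steps 1, 2, 3, 7, 8, 10, 11, 12; the geranyl acetate branch through steps 4, 5, 6 is equally long).

**Steps most likely to fail, with fallbacks**

Step 7 (the proposed new reaction). The risks are partial formation of the 2′Z olefin if the allyl nickel intermediate collapses before syn/anti equilibration, hydride delivery to C3′ instead of C1′, competing hydrosilylation of the enal, and insufficient enantioselectivity. The fallback uses known chemistry only, sets out from 14 and 4 and comes back to the route at 15.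
- Enal 14 is propargylated with allenylboronic acid pinacol ester under chiral phosphoric acid catalysis (TRIP, the enantiomer that gives Si-face attack, toluene, 4 Å sieves, 0 °C) to give (4S,5E)-9,9-dimethoxy-6-methylnon-5-en-1-yn-4-ol F1.
- Et3SiCl and imidazole convert it into triethyl[(4S,5E)-9,9-dimethoxy-6-methylnon-5-en-1-yn-4-yloxy]silane F2.
- In parallel, bromide 4 undergoes bromine–lithium exchange (n-BuLi, THF, −78 °C, quenched within minutes to outrun O-to-C silyl migration) and DMF trapping to give 2,5-bis(tert-butyldimethylsilyloxy)-3-methylbenzaldehyde F3.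
- NaBH4 reduces it to [2,5-bis(tert-butyldimethylsilyloxy)-3-methylphenyl]methanol F4.
- MsCl/Et3N and then LiCl take it through 2,5-bis(tert-butyldimethylsilyloxy)-3-methylbenzyl methanesulfonate F5 to 2,5-bis(tert-butyldimethylsilyloxy)-3-methylbenzyl chloride F6.
- Zirconium-catalysed syn-methylalumination of F2 (Me3Al, Cp2ZrCl2 20 mol%, CH2Cl2, 1 equiv H2O as accelerator, −20 °C, kept short and cold to spare the acetal) gives dimethyl[(1E,4S,5E)-9,9-dimethoxy-2,6-dimethyl-4-(triethylsilyloxy)nona-1,5-dienyl]alane F7.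
- F7 is cross-coupled in the same flask with F6 (NiCl2(PPh3)2 3 mol% reduced by n-BuLi to zerovalent nickel, THF, rt) to give 15, with the 2′E geometry fixed by the syn carbometalation.

Step 9 (the acyl ylide, on which step 10 depends). The β,γ-unsaturated acid chloride can form a vinylketene or slip into conjugation under the basic ylide, and the hindered ylide may then olefinate slowly. The fallback sets out from 16 and comes back at 23, bypassing 21 and 22.
- Wittig reaction of 16 with commercial 2-(triphenylphosphoranylidene)propanal (toluene, 80 °C) gives 2-[(2E,5S,6E,10E)-5-hydroxy-3,7,11-trimethyl-12-oxododeca-2,6,10-trienyl]-6-methyl-1,4-bis(tert-butyldimethylsilyloxy)benzene F8.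
- Ac2O/pyridine gives (2E,5S,6E,10E)-1-[2,5-bis(tert-butyldimethylsilyloxy)-3-methylphenyl]-3,7,11-trimethyl-12-oxododeca-2,6,10-trien-5-yl acetate F9.
- α-Selective 1,2-addition of prenylbarium chloride (prenyl chloride and activated barium from BaI2 and lithium biphenylide, THF, −78 °C) gives (2E,5S,6E,10E)-1-[2,5-bis(tert-butyldimethylsilyloxy)-3-methylphenyl]-12-hydroxy-3,7,11,15-tetramethylhexadeca-2,6,10,14-tetraen-5-yl acetate F10 as a mixture of C12′ epimers.
- Dess–Martin periodinane buffered with NaHCO3 oxidises F10 to 23.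

Step 12 (final unmasking). The free hydroquinone oxidises readily in air, and fluoride basicity threatens the acetate and the skipped enone. The fallback sets out from 23 and comes back at 24 by going through the quinone on purpose.
- Oxidative desilylation of 23 with (NH4)2Ce(NO3)6 (MeCN/H2O, 0 °C) gives the chromatographically stable (2E,5S,6E,10E)-3,7,11,15-tetramethyl-1-(5-methyl-3,6-dioxocyclohexa-1,4-dienyl)-12-oxohexadeca-2,6,10,14-tetraen-5-yl acetate F11.
- Two-phase reduction with aqueous Na2S2O4 (EtOAc, rt, argon) gives 24 just before use.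

**Further compounds**
F1 | step 7 | (4S,5E)-9,9-dimethoxy-6-methylnon-5-en-1-yn-4-ol | O[C@H](/C=C(\C)CCC(OC)OC)CC#C
F2 | step 7 | triethyl[(4S,5E)-9,9-dimethoxy-6-methylnon-5-en-1-yn-4-yloxy]silane | CC[Si](CC)(CC)O[C@H](/C=C(\C)CCC(OC)OC)CC#C
F3 | step 7 | 2,5-bis(tert-butyldimethylsilyloxy)-3-methylbenzaldehyde | O=Cc1cc(O[Si](C)(C)C(C)(C)C)cc(C)c1O[Si](C)(C)C(C)(C)C
F4 | step 7 | [2,5-bis(tert-butyldimethylsilyloxy)-3-methylphenyl]methanol | OCc1cc(O[Si](C)(C)C(C)(C)C)cc(C)c1O[Si](C)(C)C(C)(C)C
F5 | step 7 | 2,5-bis(tert-butyldimethylsilyloxy)-3-methylbenzyl methanesulfonate | CS(=O)(=O)OCc1cc(O[Si](C)(C)C(C)(C)C)cc(C)c1O[Si](C)(C)C(C)(C)C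
F6 | step 7 | 2,5-bis(tert-butyldimethylsilyloxy)-3-methylbenzyl chloride | ClCc1cc(O[Si](C)(C)C(C)(C)C)cc(C)c1O[Si](C)(C)C(C)(C)C
F7 | step 7 | dimethyl[(1E,4S,5E)-9,9-dimethoxy-2,6-dimethyl-4-(triethylsilyloxy)nona-1,5-dienyl]alane | CC[Si](CC)(CC)O[C@H](/C=C(\C)CCC(OC)OC)C/C(C)=C/[Al](C)C
F8 | step 9 | 2-[(2E,5S,6E,10E)-5-hydroxy-3,7,11-trimethyl-12-oxododeca-2,6,10-trienyl]-6-methyl-1,4-bis(tert-butyldimethylsilyloxy)benzene | O[C@H](/C=C(\C)CC/C=C(\C)C=O)C/C(C)=C/Cc1cc(O[Si](C)(C)C(C)(C)C)cc(C)c1O[Si](C)(C)C(C)(C)C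
F9 | step 9 | (2E,5S,6E,10E)-1-[2,5-bis(tert-butyldimethylsilyloxy)-3-methylphenyl]-3,7,11-trimethyl-12-oxododeca-2,6,10-trien-5-yl acetate | CC(=O)O[C@H](/C=C(\C)CC/C=C(\C)C=O)C/C(C)=C/Cc1cc(O[Si](C)(C)C(C)(C)C)cc(C)c1O[Si](C)(C)C(C)(C)C
F10 | step 9 | (2E,5S,6E,10E)-1-[2,5-bis(tert-butyldimethylsilyloxy)-3-methylphenyl]-12-hydroxy-3,7,11,15-tetramethylhexadeca-2,6,10,14-tetraen-5-yl acetate (C12 epimers) | CC(=O)O[C@H](/C=C(\C)CC/C=C(\C)C(O)CC=C(C)C)C/C(C)=C/Cc1cc(O[Si](C)(C)C(C)(C)C)cc(C)c1O[Si](C)(C)C(C)(C)C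
F11 | step 12 | (2E,5S,6E,10E)-3,7,11,15-tetramethyl-1-(5-methyl-3,6-dioxocyclohexa-1,4-dienyl)-12-oxohexadeca-2,6,10,14-tetraen-5-yl acetate | CC(=O)O[C@H](/C=C(\C)CC/C=C(\C)C(=O)CC=C(C)C)C/C(C)=C/CC1=CC(=O)C=C(C)C1=O
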